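**Retrosynthetic overview**

1. 22 ⇐ 21 (three MOM ethers removed) ⇐ 17 (a temporary allyl ester on C3 leaves as CO2; C3–OH is then set trans to ring B under thermodynamic control from C2).
2. 17 ⇐ 16 by the key disconnection C3–C4: a carbene-catalysed intramolecular crossed benzoin reaction of a racemic keto aldehyde under dynamic kinetic resolution. It closes ring C, the only ring that has to be built; rings A and B are bought.
3. Enabling feature: the acyloin C4(=O)–C3(OH) of ring C, with C4 as the formyl carbon on ring A and C3 as a ketone in 16, together with the C2–H that lies between O1, ring B and that ketone, so that C2 racemises freely before ring closure and is fixed after it.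
4. 16 ⇐ phenol 8 (ring A) + β-chloro α-keto ester 15 (ring B) by O-alkylation (O1–C2); 15 ⇐ vanillin MOM ether 10 + allyl dichloroacetate 13 (Darzens reaction).
5. 8 ⇐ 2,4,6-trihydroxybenzaldehyde 1 by bis-MOM protection, O-(1,1-dimethylpropargyl)ation, Lindlar reduction and aromatic Claisen rearrangement, which places the prenyl group next to the freed OH (future O1 and C8).

Key step: step 9

Assumption (chemistry): the (5aR,10bS) antipode of the aminoindanol-derived triazolium salt is taken to consume the (2R)-enantiomer of 16; the sense of induction has to be confirmed on the first run, and the (5aS,10bR) salt is used instead if it is the opposite.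

**Route**

Step 1
Reactants: 1 2,4,6-trihydroxybenzaldehyde; 2 chloromethyl methyl ether (MOMCl)
Product: 3 2-hydroxy-4,6-bis(methoxymethoxy)benzaldehyde
Conditions: MOMCl (2.1 equiv), i-Pr2NEt, CH2Cl2, 0 °C → rt
Reagents that add atoms: chloromethyl methyl ether (MOMCl, 2), COCCl
Why: Williamson-type MOM protection should take the para OH and one ortho OH and leave the OH that is hydrogen-bonded to the formyl group free, which is the oxygen that becomes O1.

Step 2
Reactants: 3 2-hydroxy-4,6-bis(methoxymethoxy)benzaldehyde; 4 3-chloro-3-methylbut-1-yne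
Product: 5 2-[(2-methylbut-3-yn-2-yl)oxy]-4,6-bis(methoxymethoxy)benzaldehyde
Conditions: 3-chloro-3-methylbut-1-yne (1.5 equiv), DBU, CuCl2·2H2O (1 mol%), MeCN, 0 °C → rt
Reagents that add atoms: 3-chloro-3-methylbut-1-yne (4), C#CC(C)(C)Cl
Why: Copper-catalysed propargylic etherification of a phenol with a tertiary propargylic chloride should give the aryl 1,1-dimethylpropargyl ether at the only free OH.

Step 3
Reactants: 5 2-[(2-methylbut-3-yn-2-yl)oxy]-4,6-bis(methoxymethoxy)benzaldehyde
Product: 6 2-[(2-methylbut-3-en-2-yl)oxy]-4,6-bis(methoxymethoxy)benzaldehyde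
Conditions: H2 (1 atm), Pd/CaCO3 poisoned with Pb(OAc)2 (Lindlar catalyst), quinoline, EtOAc, rt
Reagents that add atoms: none
Why: Lindlar semi-hydrogenation should stop at the terminal alkene and leave the aldehyde and the MOM acetals untouched.

Step 4
Reactants: 6 2-[(2-methylbut-3-en-2-yl)oxy]-4,6-bis(methoxymethoxy)benzaldehyde
Product: 8 2-hydroxy-4,6-bis(methoxymethoxy)-3-(3-methylbut-2-en-1-yl)benzaldehyde, via Claisen dienone 7 (not isolated)
Conditions: xylene, 130 °C, Ar
Reagents that add atoms: none
Why: The aromatic Claisen rearrangement of the 1,1-dimethylallyl ether delivers the inverted allyl unit, a normal prenyl group, to the only free ortho carbon, and tautomerisation of dienone 7 restores the phenol between the formyl and prenyl groups.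

Step 5
Reactants: 9 vanillin; 2 chloromethyl methyl ether (MOMCl)
Product: 10 3-methoxy-4-(methoxymethoxy)benzaldehyde
Conditions: MOMCl, i-Pr2NEt, CH2Cl2, 0 °C → rt
Reagents that add atoms: chloromethyl methyl ether (MOMCl, 2), COCCl
Why: Standard MOM protection of the single phenol gives a ring B aldehyde whose protecting group matches those of ring A.

Step 6
Reactants: 11 dichloroacetyl chloride; 12 prop-2-en-1-ol (allyl alcohol)
Product: 13 allyl dichloroacetate
Conditions: pyridine, CH2Cl2, 0 °C
Reagents that add atoms: dichloroacetyl chloride (11), O=C(Cl)C(Cl)Cl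
Why: Acylation of the alcohol by the acid chloride gives the Darzens partner as an allyl ester that can later be removed under neutral palladium catalysis.

Step 7
Reactants: 10 3-methoxy-4-(methoxymethoxy)benzaldehyde; 13 allyl dichloroacetate
Product: 15 allyl 3-chloro-3-[3-methoxy-4-(methoxymethoxy)phenyl]-2-oxopropanoate (racemic), via chloroglycidate 14 (not isolated)
Conditions: t-BuOK, THF, −78 °C → rt
Reagents that add atoms: allyl dichloroacetate (13), C=CCOC(=O)C(Cl)Cl
Why: The Darzens reaction with a dichloroacetate gives α-chloroglycidic ester 14, which should rearrange by ionisation at the benzylic carbon and 1,2-chloride shift to the β-chloro α-keto ester; the new centre is racemic and need not be controlled.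

Step 8
Reactants: 8 2-hydroxy-4,6-bis(methoxymethoxy)-3-(3-methylbut-2-en-1-yl)benzaldehyde; 15 allyl 3-chloro-3-[3-methoxy-4-(methoxymethoxy)phenyl]-2-oxopropanoate
Product: 16 allyl 3-[2-formyl-3,5-bis(methoxymethoxy)-6-(3-methylbut-2-en-1-yl)phenoxy]-3-[3-methoxy-4-(methoxymethoxy)phenyl]-2-oxopropanoate (racemic)
Conditions: K2CO3, NaI (10 mol%), acetone, 0 °C → rt
Reagents that add atoms: 15 allyl 3-chloro-3-[3-methoxy-4-(methoxymethoxy)phenyl]-2-oxopropanoate, C=CCOC(=O)C(=O)C(Cl)c1ccc(OCOC)c(OC)c1
Why: SN2 O-alkylation of the salicylaldehyde-type phenoxide by the doubly activated benzylic α-keto chloride (the first stage of a Rap–Stoermer reaction) forms the O1–C2 bond; C2 is made racemic on purpose.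

Step 9
Reactants: 16 allyl 3-[2-formyl-3,5-bis(methoxymethoxy)-6-(3-methylbut-2-en-1-yl)phenoxy]-3-[3-methoxy-4-(methoxymethoxy)phenyl]-2-oxopropanoate (racemic)
Product: 17 allyl (2R,3R)-3-hydroxy-2-[3-methoxy-4-(methoxymethoxy)phenyl]-5,7-bis(methoxymethoxy)-8-(3-methylbut-2-en-1-yl)-4-oxo-3,4-dihydro-2H-chromene-3-carboxylate
Conditions: (5aR,10bS)-2-(pentafluorophenyl)-5a,10b-dihydro-4H,6H-indeno[2,1-b][1,2,4]triazolo[4,3-d][1,4]oxazin-2-ium tetrafluoroborate (10 mol%), K2CO3 (20 mol%), toluene, 4 Å molecular sieves, 0 °C → rt, Ar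
Reagents that add atoms: none
Why: The triazolylidene adds to the formyl group on ring A, the only carbonyl of 16 that carries a formyl hydrogen, and the Breslow intermediate attacks the C3 ketone through its C4 carbon; proton transfer and loss of the carbene give the tertiary acyloin and close ring C. The closest known reaction types are the carbene-catalysed intramolecular crossed aldehyde–ketone benzoin reaction that gives 3-hydroxychroman-4-ones and the dynamic kinetic cross-benzoin reaction of β-stereogenic α-keto esters. Ring C closes in the 6-exo-trig mode (C4 onto the C3 carbonyl). C2 is controlled by the catalyst through dynamic kinetic resolution: its hydrogen lies between ring B, O1 and the C3 keto ester carbonyl, so the two enantiomers of 16 interconvert through the enol much faster than either cyclises and the chiral carbene should funnel the racemate into the (2R) series; C3 is set by a chair-like transition state with ring B equatorial and the Breslow OH hydrogen-bonded to the ketone oxygen (expected 3R), but this centre is rebuilt in step 10, so either C3 epimer serves. The step needs donor/acceptor chemoselectivity, and the allyl ester on C3 secures it: as a ketone the C3 carbonyl cannot become an acyl anion, so the loss of the O1 aryloxide that a C3 aldehyde would suffer through its own Breslow intermediate is excluded, while the ester raises both the electrophilicity of C3 and the acidity of C2–H. The competing 5-exo aldol addition of the enol of 16 to the formyl group is reversible, because its adduct has a quaternary carbon and cannot dehydrate, so it should drain back into the benzoin pathway.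

Step 10
Reactants: 17 allyl (2R,3R)-3-hydroxy-2-[3-methoxy-4-(methoxymethoxy)phenyl]-5,7-bis(methoxymethoxy)-8-(3-methylbut-2-en-1-yl)-4-oxo-3,4-dihydro-2H-chromene-3-carboxylate
Product: 21 (2R,3R)-3-hydroxy-2-[3-methoxy-4-(methoxymethoxy)phenyl]-5,7-bis(methoxymethoxy)-8-(3-methylbut-2-en-1-yl)chroman-4-one, via carboxylic acid 18 (not isolated), via enediol 19 (not isolated), via cis epimer 20 (not isolated)
Conditions: Pd(PPh3)4 (5 mol%), morpholine (3 equiv), THF, rt, Ar; then DBU (10 mol%), 0 °C, until the cis/trans ratio no longer changes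
Reagents that add atoms: none
Why: Tsuji–Trost transfer of the allyl group to morpholine frees β-keto acid 18, which loses CO2 to enediol 19 and ketonises to the conjugated aryl ketone as C3 epimers; DBU-mediated enolisation, which can reach only C3 because C2 has no acidic hydrogen, should then convert cis epimer 20 into the diequatorial 2,3-trans isomer 21, so C3 is set under thermodynamic control by the C2 centre fixed in step 9.

Step 11
Reactants: 21 (2R,3R)-3-hydroxy-2-[3-methoxy-4-(methoxymethoxy)phenyl]-5,7-bis(methoxymethoxy)-8-(3-methylbut-2-en-1-yl)chroman-4-one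
Product: 22 (2R,3R)-3,5,7-trihydroxy-2-(4-hydroxy-3-methoxyphenyl)-8-(3-methylbut-2-en-1-yl)chroman-4-one
Conditions: HCl (3 M aq.), MeOH, 40 °C
Reagents that add atoms: none
Why: Acid-catalysed transacetalisation to methanol removes the three MOM groups under conditions mild enough that the prenyl group should not cyclise onto the 7-OH and neither stereocentre should epimerise.

**Compound list**

1 | 2,4,6-trihydroxybenzaldehyde | O=Cc1c(O)cc(O)cc1O | starting material
2 | chloromethyl methyl ether (MOMCl) | COCCl | starting material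
3 | 2-hydroxy-4,6-bis(methoxymethoxy)benzaldehyde | O=Cc1c(O)cc(OCOC)cc1OCOC | intermediate
4 | 3-chloro-3-methylbut-1-yne | C#CC(C)(C)Cl | starting material
5 | 2-[(2-methylbut-3-yn-2-yl)oxy]-4,6-bis(methoxymethoxy)benzaldehyde | O=Cc1c(OC(C)(C)C#C)cc(OCOC)cc1OCOC | intermediate
6 | 2-[(2-methylbut-3-en-2-yl)oxy]-4,6-bis(methoxymethoxy)benzaldehyde | O=Cc1c(OC(C)(C)C=C)cc(OCOC)cc1OCOC | intermediate
7 | 2,4-bis(methoxymethoxy)-5-(3-methylbut-2-en-1-yl)-6-oxocyclohexa-1,3-diene-1-carbaldehyde (racemic, not isolated) | O=CC1=C(OCOC)C=C(OCOC)C(CC=C(C)C)C1=O | intermediate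
8 | 2-hydroxy-4,6-bis(methoxymethoxy)-3-(3-methylbut-2-en-1-yl)benzaldehyde | O=Cc1c(O)c(CC=C(C)C)c(OCOC)cc1OCOC | intermediate
9 | vanillin (4-hydroxy-3-methoxybenzaldehyde) | COc1cc(C=O)ccc1O | starting material
10 | 3-methoxy-4-(methoxymethoxy)benzaldehyde | COCOc1ccc(C=O)cc1OC | intermediate
11 | dichloroacetyl chloride | O=C(Cl)C(Cl)Cl | starting material
12 | prop-2-en-1-ol (allyl alcohol) | C=CCO | starting material
13 | allyl dichloroacetate | C=CCOC(=O)C(Cl)Cl | intermediate
14 | allyl 2-chloro-3-[3-methoxy-4-(methoxymethoxy)phenyl]oxirane-2-carboxylate (racemic, not isolated) | C=CCOC(=O)C1(Cl)OC1c1ccc(OCOC)c(OC)c1 | intermediate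
15 | allyl 3-chloro-3-[3-methoxy-4-(methoxymethoxy)phenyl]-2-oxopropanoate (racemic) | C=CCOC(=O)C(=O)C(Cl)c1ccc(OCOC)c(OC)c1 | intermediate
16 | allyl 3-[2-formyl-3,5-bis(methoxymethoxy)-6-(3-methylbut-2-en-1-yl)phenoxy]-3-[3-methoxy-4-(methoxymethoxy)phenyl]-2-oxopropanoate (racemic) | C=CCOC(=O)C(=O)C(Oc1c(C=O)c(OCOC)cc(OCOC)c1CC=C(C)C)c1ccc(OCOC)c(OC)c1 | intermediate
17 | allyl (2R,3R)-3-hydroxy-2-[3-methoxy-4-(methoxymethoxy)phenyl]-5,7-bis(methoxymethoxy)-8-(3-methylbut-2-en-1-yl)-4-oxo-3,4-dihydro-2H-chromene-3-carboxylate | COCOc1ccc([C@H]2Oc3c(CC=C(C)C)c(OCOC)cc(OCOC)c3C(=O)[C@@]2(O)C(=O)OCC=C)cc1OC | intermediate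
18 | (2R,3R)-3-hydroxy-2-[3-methoxy-4-(methoxymethoxy)phenyl]-5,7-bis(methoxymethoxy)-8-(3-methylbut-2-en-1-yl)-4-oxo-3,4-dihydro-2H-chromene-3-carboxylic acid (not isolated) | COCOc1ccc([C@H]2Oc3c(CC=C(C)C)c(OCOC)cc(OCOC)c3C(=O)[C@@]2(O)C(=O)O)cc1OC | intermediate
19 | (2R)-2-[3-methoxy-4-(methoxymethoxy)phenyl]-5,7-bis(methoxymethoxy)-8-(3-methylbut-2-en-1-yl)-2H-chromene-3,4-diol (not isolated) | COCOc1ccc([C@H]2Oc3c(CC=C(C)C)c(OCOC)cc(OCOC)c3C(O)=C2O)cc1OC | intermediate
20 | (2R,3S)-3-hydroxy-2-[3-methoxy-4-(methoxymethoxy)phenyl]-5,7-bis(methoxymethoxy)-8-(3-methylbut-2-en-1-yl)chroman-4-one (cis epimer, not isolated) | COCOc1ccc([C@H]2Oc3c(CC=C(C)C)c(OCOC)cc(OCOC)c3C(=O)[C@H]2O)cc1OC | intermediate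
21 | (2R,3R)-3-hydroxy-2-[3-methoxy-4-(methoxymethoxy)phenyl]-5,7-bis(methoxymethoxy)-8-(3-methylbut-2-en-1-yl)chroman-4-one | COCOc1ccc([C@H]2Oc3c(CC=C(C)C)c(OCOC)cc(OCOC)c3C(=O)[C@@H]2O)cc1OC | intermediate
22 | (2R,3R)-3,5,7-trihydroxy-2-(4-hydroxy-3-methoxyphenyl)-8-(3-methylbut-2-en-1-yl)chroman-4-one | COc1cc([C@H]2Oc3c(CC=C(C)C)c(O)cc(O)c3C(=O)[C@@H]2O)ccc1O | target

**Step count and risks**

Total step count: 11. Longest linear sequence: 8 steps (steps 1, 2, 3, 4, 8, 9, 10, 11, counted from 1).

Steps most likely to fail: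

1. Step 9 (key step). The carbene may add only slowly to the formyl group, which is electron-rich and flanked by two ortho oxygen substituents. The enol of 16 may be diverted into the aldol manifold and trapped there by lactonisation onto the allyl ester. The catalyst may also discriminate the two interconverting enantiomers incompletely. Fallback (sets out from 16, returns at 21): catalyst control of configuration is given up in favour of a racemic ring closure and a physical resolution. 16 is cyclised with the small achiral carbene generated from 3-benzyl-5-(2-hydroxyethyl)-4-methylthiazolium chloride and Et3N (THF, 40 °C), which should tolerate the crowded formyl group better; this gives 17 as the racemate, that is 17 together with its enantiomer, allyl (2S,3S)-3-hydroxy-2-[3-methoxy-4-(methoxymethoxy)phenyl]-5,7-bis(methoxymethoxy)-8-(3-methylbut-2-en-1-yl)-4-oxo-3,4-dihydro-2H-chromene-3-carboxylate F1. The racemate is taken through the conditions of step 10, which should give 21 together with its enantiomer, (2S,3S)-3-hydroxy-2-[3-methoxy-4-(methoxymethoxy)phenyl]-5,7-bis(methoxymethoxy)-8-(3-methylbut-2-en-1-yl)chroman-4-one F2. The two are separated by preparative chromatography on a cellulose tris(3,5-dimethylphenylcarbamate) phase, and 21 rejoins the route at step 11.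

2. Step 10. Protonation of the enediol is expected to occur mainly anti to ring B and so to favour the cis epimer. The base-mediated correction may stay incomplete, or the C3 enolate may open ring C by β-elimination of the O1 phenoxide. Fallback (sets out from 20, returns at 22): the DBU equilibration is omitted and the C3 epimers are separated after the palladium stage. 21 goes on to step 11. The cis epimer 20 is inverted at C3 by a Mitsunobu reaction (HCO2H, PPh3, DIAD, THF, 0 °C) to the trans formate, (2R,3R)-2-[3-methoxy-4-(methoxymethoxy)phenyl]-5,7-bis(methoxymethoxy)-8-(3-methylbut-2-en-1-yl)-4-oxochroman-3-yl formate F3. HCl in MeOH as in step 11 should then cleave the formate together with the three MOM groups and give 22.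

3. Step 8. O-Alkylation of the hindered, hydrogen-bonded phenoxide may be outrun by solvolysis or enolisation of the labile benzylic chloride 15, and the acidic product may be consumed by base. Fallback (sets out from 10 and 8, returns at 16): the substitution is replaced by an epoxide opening followed by oxidation. A Darzens reaction of 10 with allyl chloroacetate (t-BuOK, THF, −78 °C) should give the more robust glycidic ester allyl trans-3-[3-methoxy-4-(methoxymethoxy)phenyl]oxirane-2-carboxylate F4 (racemic). The phenoxide of 8 (Cs2CO3, DMF, 60 °C) should open it at the benzylic carbon to allyl 3-[2-formyl-3,5-bis(methoxymethoxy)-6-(3-methylbut-2-en-1-yl)phenoxy]-2-hydroxy-3-[3-methoxy-4-(methoxymethoxy)phenyl]propanoate F5 (racemic diastereomers). Oxidation of the secondary alcohol with the periodinane 1,1,1-triacetoxy-1,1-dihydro-1,2-benziodoxol-3(1H)-one (NaHCO3, CH2Cl2, 0 °C) then gives 16.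

Further compounds
F1 | step 9 | allyl (2S,3S)-3-hydroxy-2-[3-methoxy-4-(methoxymethoxy)phenyl]-5,7-bis(methoxymethoxy)-8-(3-methylbut-2-en-1-yl)-4-oxo-3,4-dihydro-2H-chromene-3-carboxylate | COCOc1ccc([C@@H]2Oc3c(CC=C(C)C)c(OCOC)cc(OCOC)c3C(=O)[C@]2(O)C(=O)OCC=C)cc1OC
F2 | step 9 | (2S,3S)-3-hydroxy-2-[3-methoxy-4-(methoxymethoxy)phenyl]-5,7-bis(methoxymethoxy)-8-(3-methylbut-2-en-1-yl)chroman-4-one | COCOc1ccc([C@@H]2Oc3c(CC=C(C)C)c(OCOC)cc(OCOC)c3C(=O)[C@H]2O)cc1OC
F3 | step 10 | (2R,3R)-2-[3-methoxy-4-(methoxymethoxy)phenyl]-5,7-bis(methoxymethoxy)-8-(3-methylbut-2-en-1-yl)-4-oxochroman-3-yl formate | COCOc1ccc([C@H]2Oc3c(CC=C(C)C)c(OCOC)cc(OCOC)c3C(=O)[C@@H]2OC=O)cc1OC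
F4 | step 8 | allyl trans-3-[3-methoxy-4-(methoxymethoxy)phenyl]oxirane-2-carboxylate (racemic) | C=CCOC(=O)C1OC1c1ccc(OCOC)c(OC)c1
F5 | step 8 | allyl 3-[2-formyl-3,5-bis(methoxymethoxy)-6-(3-methylbut-2-en-1-yl)phenoxy]-2-hydroxy-3-[3-methoxy-4-(methoxymethoxy)phenyl]propanoate (racemic diastereomers) | C=CCOC(=O)C(O)C(Oc1c(C=O)c(OCOC)cc(OCOC)c1CC=C(C)C)c1ccc(OCOC)c(OC)c1
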